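**Assumption:** (R)-4-methylcyclopent-2-en-1-one (1) and (R)-but-3-ene-1,2-diol (8) are bought as single enantiomers; locants C1–C13 are those of the target skeleton (C1 ketone, C2=C3, C4–CH3, C5 H2, C6 lactone O–CH, C7, C8, C9, C10 carbinol, C11=C13 methylene, C12 lactone C=O), which is also guaiane numbering for the 5/7-fused intermediates.

## Retrosynthetic overview

1. Target 24 ⇐ acylation of C9–OH ⇐ hydrolytic opening (inversion at C9) of the 9,10-epoxy ketone 22.
2. 22 (ten-membered ring, Z-enone) ⇐ ring expansion: alkoxy-radical β-scission of the C1–C5 fusion bond of the 5/7-fused carbinol 21.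
3. 21 ⇐ C8–OH-directed epoxidation and ring-closing metathesis (C9=C10, seven-membered ring) of diene 16.
4. 16 ⇐ alkyne cyclocarbonylation (α-methylene lactone) ⇐ C6–C7 propargylation of aldehyde 7 with propargylic mesylate 13.
5. Rings in order: cyclopentene (purchased) → γ-lactone → cycloheptene → oxirane → cyclodecenone (5 + 7 → 10).

## Route

Step 1
Reactants: 1 (R)-4-methylcyclopent-2-en-1-one; 2 formaldehyde
Product: 3 (4S,5S)-5-(hydroxymethyl)-4-methylcyclopent-2-en-1-one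
Conditions: LiN(iPr)2, THF, −78 °C; then CH2O gas (cracked paraformaldehyde), −78 °C; AcOH quench
Reagents that add atoms: none
Why: Kinetic α′-deprotonation at C5 and aldol addition to formaldehyde on the enolate face anti to the C4 methyl (directed aldol, hydroxymethylation) give the trans-4,5 ketol.

Step 2
Reactants: 3 (4S,5S)-5-(hydroxymethyl)-4-methylcyclopent-2-en-1-one; 4 isopropenylmagnesium bromide
Product: 6 (1S,4S,5S)-4-methyl-1-(prop-1-en-2-yl)-1-[(triethylsilyl)oxy]-5-{[(triethylsilyl)oxy]methyl}cyclopent-2-ene, via diol 5 (not isolated)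
Conditions: CeCl3, THF, −78 °C; then Et3SiOTf, 2,6-lutidine, −78 → 0 °C
Reagents that add atoms: triethylsilyl trifluoromethanesulfonate, CC[Si](CC)(CC)OS(=O)(=O)C(F)(F)F
Why: Cerium-assisted Grignard 1,2-addition to the enone carbonyl occurs anti to the C5 substituent and both alkoxides are silylated in the same flask; C1 and C5 are erased in step 12, so their ratio does not matter.

Step 3
Reactants: 6 (1S,4S,5S)-4-methyl-1-(prop-1-en-2-yl)-1-[(triethylsilyl)oxy]-5-{[(triethylsilyl)oxy]methyl}cyclopent-2-ene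
Product: 7 (1R,2S,5S)-5-methyl-2-(prop-1-en-2-yl)-2-[(triethylsilyl)oxy]cyclopent-3-ene-1-carbaldehyde
Conditions: (COCl)2, DMSO, CH2Cl2, −78 → −40 °C; Et3N, −78 → 0 °C; used at once
Reagents that add atoms: none
Why: Swern oxidative desilylation cleaves and oxidises only the primary triethylsilyl ether, while the hindered tertiary silyl ether survives.

Step 4
Reactants: 8 (R)-but-3-ene-1,2-diol
Product: 9 (R)-3,4-bis[(triethylsilyl)oxy]but-1-ene
Conditions: Et3SiCl, imidazole, DMF, 0 → 23 °C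
Reagents that add atoms: chlorotriethylsilane, CC[Si](Cl)(CC)CC
Why: Standard bis-silylation of the diol; the stereocentre (future C8) is untouched.

Step 5
Reactants: 9 (R)-3,4-bis[(triethylsilyl)oxy]but-1-ene; 10 ethynylmagnesium bromide
Product: 12 (3S,4R)-4-[(triethylsilyl)oxy]hex-5-en-1-yn-3-ol, via silyloxy aldehyde 11 (not isolated)
Conditions: (COCl)2, DMSO, CH2Cl2, −78 → −40 °C; Et3N; then HC≡CMgBr (excess), THF, −78 °C
Reagents that add atoms: none
Why: Swern oxidative desilylation gives the labile α-silyloxy aldehyde, which is trapped by the alkynyl Grignard under Felkin–Anh (non-chelation) control to give the 3,4-anti alcohol (about 5:1, minor syn isomer removed by chromatography).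

Step 6
Reactants: 12 (3S,4R)-4-[(triethylsilyl)oxy]hex-5-en-1-yn-3-ol
Product: 13 (3S,4R)-4-[(triethylsilyl)oxy]hex-5-en-1-yn-3-yl methanesulfonate
Conditions: MsCl, Et3N, CH2Cl2, −78 → 0 °C
Reagents that add atoms: methanesulfonyl chloride, CS(=O)(=O)Cl
Why: O-sulfonylation with retention at carbon provides the propargylic electrophile.

Step 7
Reactants: 7 (1R,2S,5S)-5-methyl-2-(prop-1-en-2-yl)-2-[(triethylsilyl)oxy]cyclopent-3-ene-1-carbaldehyde; 13 (3S,4R)-4-[(triethylsilyl)oxy]hex-5-en-1-yn-3-yl methanesulfonate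
Product: 14 (1S,2S,3R)-2-ethynyl-1-[(1S,2S,5S)-5-methyl-2-(prop-1-en-2-yl)-2-[(triethylsilyl)oxy]cyclopent-3-en-1-yl]-3-[(triethylsilyl)oxy]pent-4-en-1-ol
Conditions: Pd(OAc)2 (5 mol %), PPh3 (5 mol %), InI (1.4 equiv), THF/HMPA 3:1, 23 °C
Reagents that add atoms: none
Why: Marshall propargylation: zerovalent palladium ionises the mesylate anti (SN2′), transmetalation gives a chiral allenylindium, and its closed SE2′ transition state adds to the aldehyde under reagent control, setting C7 with net inversion and C6 anti to it (the trans-lactone relationship).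

Step 8
Reactants: 14 (1S,2S,3R)-2-ethynyl-1-[(1S,2S,5S)-5-methyl-2-(prop-1-en-2-yl)-2-[(triethylsilyl)oxy]cyclopent-3-en-1-yl]-3-[(triethylsilyl)oxy]pent-4-en-1-ol
Product: 16 (4R,5S)-4-[(1R)-1-hydroxyprop-2-en-1-yl]-3-methylidene-5-[(1S,2S,5S)-5-methyl-2-(prop-1-en-2-yl)-2-[(triethylsilyl)oxy]cyclopent-3-en-1-yl]oxolan-2-one, via bis-silyl lactone 15 (not isolated)
Conditions: PdCl2 (10 mol %), thiourea (40 mol %), CO (1 atm), acetone, 50 °C; then HF·pyridine, pyridine, THF, 0 °C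
Reagents that add atoms: carbon monoxide, [C-]#[O+]
Why: Norton-type palladium-catalysed cyclocarbonylation of the homopropargylic alcohol builds the α-methylene-γ-butyrolactone with C6 and C7 unchanged, and buffered HF then removes only the less hindered secondary allylic silyl ether.

Step 9
Reactants: 16 (4R,5S)-4-[(1R)-1-hydroxyprop-2-en-1-yl]-3-methylidene-5-[(1S,2S,5S)-5-methyl-2-(prop-1-en-2-yl)-2-[(triethylsilyl)oxy]cyclopent-3-en-1-yl]oxolan-2-one
Product: 17 (1S,4S,5S,6S,7R,8R)-8-hydroxy-1-[(triethylsilyl)oxy]guaia-2,9,11(13)-trien-12,6-olide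
Conditions: second-generation Grubbs catalyst (H2IMes)(PCy3)Cl2Ru=CHPh (10 mol %), 1,4-benzoquinone (20 mol %), toluene (2 mM), 80 °C
Reagents that add atoms: none
Why: Ring-closing metathesis of the C8 vinyl group with the isopropenyl group closes the seven-membered ring with a necessarily cis trisubstituted C9=C10 alkene; the free allylic hydroxyl speeds initiation and benzoquinone suppresses allylic-alcohol isomerisation.

Step 10
Reactants: 17 (1S,4S,5S,6S,7R,8R)-8-hydroxy-1-[(triethylsilyl)oxy]guaia-2,9,11(13)-trien-12,6-olide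
Product: 18 (1S,4S,5S,6S,7R,8S,9S,10S)-9,10-epoxy-8-hydroxy-1-[(triethylsilyl)oxy]guaia-2,11(13)-dien-12,6-olide
Conditions: VO(acac)2 (5 mol %), t-BuOOH (1.5 equiv), CH2Cl2, 0 → 23 °C
Reagents that add atoms: tert-butyl hydroperoxide, CC(C)(C)OO
Why: Hydroxyl-directed vanadium-catalysed epoxidation of the cycloheptenol delivers oxygen to the C9=C10 face syn to C8–OH, setting C10 in its final configuration and C9 for later inversion; the silylated C1 oxygen cannot direct.

Step 11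
Reactants: 18 (1S,4S,5S,6S,7R,8S,9S,10S)-9,10-epoxy-8-hydroxy-1-[(triethylsilyl)oxy]guaia-2,11(13)-dien-12,6-olide; 19 (E)-but-2-enoic acid
Product: 21 (1S,4S,5S,6S,7S,8S,9S,10S)-8-[(E)-but-2-enoyloxy]-9,10-epoxy-1-hydroxyguaia-2,11(13)-dien-12,6-olide, via silyl ether crotonate 20 (not isolated)
Conditions: N,N′-diisopropylcarbodiimide, DMAP, CH2Cl2, 0 → 23 °C; then Bu4NF, AcOH, THF, 0 → 23 °C
Reagents that add atoms: none
Why: Steglich esterification acylates the only free hydroxyl (C8), and acetic-acid-buffered fluoride then frees the tertiary C1 alcohol without touching epoxide, esters or the methylene lactone.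

Step 12
Reactants: 21 (1S,4S,5S,6S,7S,8S,9S,10S)-8-[(E)-but-2-enoyloxy]-9,10-epoxy-1-hydroxyguaia-2,11(13)-dien-12,6-olide
Product: 22 (4R,6R,7S,8S,9S,10S)-8-[(E)-but-2-enoyloxy]-9,10-epoxy-1-oxogermacra-2(Z),11(13)-dien-12,6-olide
Conditions: [Ir(dF(CF3)ppy)2(5,5′-d(CF3)bpy)]PF6 (2 mol %), 2,4,6-triisopropylbenzenethiol (20 mol %), 2,4,6-collidine (30 mol %), PhCF3 (0.02 M), 450 nm LEDs, 25 °C
Reagents that add atoms: none
Why: Proposed new method: proton-coupled electron transfer from the tertiary O–H (excited trivalent iridium oxidant, collidine base) gives the C1 alkoxy radical, whose only productive β-scission is the C1–C5 fusion bond (C1–C2 would give a vinyl radical, C1–C10 an oxiranyl σ-radical), and the secondary C5 radical is reduced by the arenethiol, so the 5/7 bicycle opens to the ten-membered ring with the cis C2=C3 geometry inherited from the cyclopentene and no new stereocentre; the closest known reaction types are the redox-neutral PCET ring opening of unstrained cyclic tertiary alcohols and hypoiodite alkoxy-radical fragmentation, neither yet shown for expanding a fused epoxy bis-allylic carbinol to a medium ring.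

Step 13
Reactants: 22 (4R,6R,7S,8S,9S,10S)-8-[(E)-but-2-enoyloxy]-9,10-epoxy-1-oxogermacra-2(Z),11(13)-dien-12,6-olide
Product: 23 (4R,6R,7S,8S,9R,10S)-8-[(E)-but-2-enoyloxy]-9,10-dihydroxy-1-oxogermacra-2(Z),11(13)-dien-12,6-olide
Conditions: HClO4 (5 mol %), THF/H2O 3:1, 0 → 23 °C
Reagents that add atoms: water, O
Why: Acid-catalysed hydrolysis of the α,β-epoxy ketone: water attacks the β-carbon C9 with inversion (C10 is deactivated by the adjacent carbonyl), setting C9 and unveiling the tertiary C10 alcohol.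

Step 14
Reactants: 23 (4R,6R,7S,8S,9R,10S)-8-[(E)-but-2-enoyloxy]-9,10-dihydroxy-1-oxogermacra-2(Z),11(13)-dien-12,6-olide; 19 (E)-but-2-enoic acid
Product: 24 (4R,6R,7S,8S,9R,10S)-8,9-bis[(E)-but-2-enoyloxy]-10-hydroxy-1-oxogermacra-2(Z),11(13)-dien-12,6-olide
Conditions: N,N′-diisopropylcarbodiimide, DMAP, CH2Cl2, 0 → 23 °C
Reagents that add atoms: none
Why: DMAP-catalysed Steglich esterification acylates the secondary C9 hydroxyl, while the tertiary C10 hydroxyl next to the ketone does not react.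

## Compound list

1 | (R)-4-methylcyclopent-2-en-1-one | O=C1C=C[C@H](C)C1 | starting material
2 | formaldehyde | C=O | starting material
3 | (4S,5S)-5-(hydroxymethyl)-4-methylcyclopent-2-en-1-one (CH2OH trans to CH3) | O=C1C=C[C@H](C)[C@H]1CO | intermediate
4 | isopropenylmagnesium bromide, CH2=C(CH3)MgBr | CC(=C)[Mg]Br | starting material
5 | (1S,4S,5S)-5-(hydroxymethyl)-4-methyl-1-(prop-1-en-2-yl)cyclopent-2-en-1-ol | CC(=C)[C@]1(O)C=C[C@H](C)[C@H]1CO | intermediate (not isolated)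
6 | (1S,4S,5S)-4-methyl-1-(prop-1-en-2-yl)-1-[(triethylsilyl)oxy]-5-{[(triethylsilyl)oxy]methyl}cyclopent-2-ene | CC(=C)[C@]1(O[Si](CC)(CC)CC)C=C[C@H](C)[C@H]1CO[Si](CC)(CC)CC | intermediate
7 | (1R,2S,5S)-5-methyl-2-(prop-1-en-2-yl)-2-[(triethylsilyl)oxy]cyclopent-3-ene-1-carbaldehyde | CC(=C)[C@]1(O[Si](CC)(CC)CC)C=C[C@H](C)[C@H]1C=O | intermediate
8 | (R)-but-3-ene-1,2-diol | C=C[C@@H](O)CO | starting material
9 | (R)-3,4-bis[(triethylsilyl)oxy]but-1-ene | C=C[C@@H](O[Si](CC)(CC)CC)CO[Si](CC)(CC)CC | intermediate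
10 | ethynylmagnesium bromide, HC≡CMgBr | C#C[Mg]Br | starting material
11 | (R)-2-[(triethylsilyl)oxy]but-3-enal | C=C[C@@H](O[Si](CC)(CC)CC)C=O | intermediate (not isolated)
12 | (3S,4R)-4-[(triethylsilyl)oxy]hex-5-en-1-yn-3-ol | C=C[C@@H](O[Si](CC)(CC)CC)[C@@H](O)C#C | intermediate
13 | (3S,4R)-4-[(triethylsilyl)oxy]hex-5-en-1-yn-3-yl methanesulfonate | C=C[C@@H](O[Si](CC)(CC)CC)[C@@H](OS(C)(=O)=O)C#C | intermediate
14 | (1S,2S,3R)-2-ethynyl-1-[(1S,2S,5S)-5-methyl-2-(prop-1-en-2-yl)-2-[(triethylsilyl)oxy]cyclopent-3-en-1-yl]-3-[(triethylsilyl)oxy]pent-4-en-1-ol | CC(=C)[C@]1(O[Si](CC)(CC)CC)C=C[C@H](C)[C@H]1[C@@H](O)[C@H](C#C)[C@H](O[Si](CC)(CC)CC)C=C | intermediate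
15 | (4S,5S)-3-methylidene-5-[(1S,2S,5S)-5-methyl-2-(prop-1-en-2-yl)-2-[(triethylsilyl)oxy]cyclopent-3-en-1-yl]-4-{(1R)-1-[(triethylsilyl)oxy]prop-2-en-1-yl}oxolan-2-one | CC(=C)[C@]1(O[Si](CC)(CC)CC)C=C[C@H](C)[C@H]1[C@H]2OC(=O)C(=C)[C@@H]2[C@H](O[Si](CC)(CC)CC)C=C | intermediate (not isolated)
16 | (4R,5S)-4-[(1R)-1-hydroxyprop-2-en-1-yl]-3-methylidene-5-[(1S,2S,5S)-5-methyl-2-(prop-1-en-2-yl)-2-[(triethylsilyl)oxy]cyclopent-3-en-1-yl]oxolan-2-one | CC(=C)[C@]1(O[Si](CC)(CC)CC)C=C[C@H](C)[C@H]1[C@H]2OC(=O)C(=C)[C@@H]2[C@H](O)C=C | intermediate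
17 | (1S,4S,5S,6S,7R,8R)-8-hydroxy-1-[(triethylsilyl)oxy]guaia-2,9,11(13)-trien-12,6-olide (5/7 trans-fused, trans-lactone) | CC1=C[C@@H](O)[C@H]2C(=C)C(=O)O[C@@H]2[C@@H]3[C@@H](C)C=C[C@@]13O[Si](CC)(CC)CC | intermediate
18 | (1S,4S,5S,6S,7R,8S,9S,10S)-9,10-epoxy-8-hydroxy-1-[(triethylsilyl)oxy]guaia-2,11(13)-dien-12,6-olide (epoxide cis to 8-OH) | C[C@]12O[C@H]1[C@@H](O)[C@H]3C(=C)C(=O)O[C@@H]3[C@@H]4[C@@H](C)C=C[C@@]24O[Si](CC)(CC)CC | intermediate
19 | (E)-but-2-enoic acid (crotonic acid) | C/C=C/C(=O)O | starting material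
20 | (1S,4S,5S,6S,7S,8S,9S,10S)-8-[(E)-but-2-enoyloxy]-9,10-epoxy-1-[(triethylsilyl)oxy]guaia-2,11(13)-dien-12,6-olide | C[C@]12O[C@H]1[C@@H](OC(=O)/C=C/C)[C@H]3C(=C)C(=O)O[C@@H]3[C@@H]4[C@@H](C)C=C[C@@]24O[Si](CC)(CC)CC | intermediate (not isolated)
21 | (1S,4S,5S,6S,7S,8S,9S,10S)-8-[(E)-but-2-enoyloxy]-9,10-epoxy-1-hydroxyguaia-2,11(13)-dien-12,6-olide | C[C@]12O[C@H]1[C@@H](OC(=O)/C=C/C)[C@H]3C(=C)C(=O)O[C@@H]3[C@@H]4[C@@H](C)C=C[C@@]24O | intermediate
22 | (4R,6R,7S,8S,9S,10S)-8-[(E)-but-2-enoyloxy]-9,10-epoxy-1-oxogermacra-2(Z),11(13)-dien-12,6-olide | C=C1C(=O)O[C@@H]2C[C@@H](C)/C=C\C(=O)[C@@]3(C)O[C@H]3[C@@H](OC(=O)/C=C/C)[C@@H]12 | intermediate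
23 | (4R,6R,7S,8S,9R,10S)-8-[(E)-but-2-enoyloxy]-9,10-dihydroxy-1-oxogermacra-2(Z),11(13)-dien-12,6-olide | C=C1C(=O)O[C@@H]2C[C@@H](C)/C=C\C(=O)[C@@](C)(O)[C@H](O)[C@@H](OC(=O)/C=C/C)[C@@H]12 | intermediate
24 | (4R,6R,7S,8S,9R,10S)-8,9-bis[(E)-but-2-enoyloxy]-10-hydroxy-1-oxogermacra-2(Z),11(13)-dien-12,6-olide (CNP0223772.1) | C=C1C(=O)O[C@@H]2C[C@@H](C)/C=C\C(=O)[C@@](C)(O)[C@H](OC(=O)/C=C/C)[C@@H](OC(=O)/C=C/C)[C@@H]12 | target

## Step count and risks

Total steps: 14. Longest linear sequence: 11 (steps 1–3 and 7–14; steps 4–6 make the mesylate arm).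

Three steps most likely to fail, with fallbacks:

- **Step 12 (proposed new ring expansion).** The thiol or base may add to the Michael acceptors, or scission may be slow. Fallback with known chemistry, setting out from 21: hypoiodite fragmentation with PhI(OAc)2 and I2 under visible light in CH2Cl2/cyclohexane cleaves the same C1–C5 bond and traps the C5 radical with iodine, giving the C5-iodo ten-membered ketone F5 as a mixture of C5 epimers; radical deiodination with (Me3Si)3SiH and AIBN in benzene at 80 °C comes back to the route at 22.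

- **Step 9 (ring-closing metathesis).** A trisubstituted alkene must form next to the quaternary, silylated C1 in a trans-fused bicycle. Fallback setting out from 16: remove the tertiary silyl ether as well (Bu4NF, AcOH) to give the diol diene F2; run the metathesis on this unprotected substrate, whose free tertiary allylic hydroxyl no longer shields the isopropenyl group, to give the tricyclic diol F3; re-silylate both hydroxyls (Et3SiOTf, 2,6-lutidine) to the bis-silyl ether F4; selective cleavage of the secondary silyl ether (HF·pyridine, pyridine, 0 °C) comes back to the route at 17.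

- **Step 7 (propargylation).** The aldehyde is hindered and β-silyloxy, and the allenylindium could undergo 1,4-elimination of the neighbouring silyloxy group. Fallback setting out from 13: copper-catalysed anti-SN2′ borylation (CuCl, Xantphos, KOt-Bu, B2pin2, THF) gives the isolable (P)-allenyl pinacolboronate F1; its phosphoric-acid-promoted allenylboration of aldehyde 7 through the same closed six-membered transition state comes back to the route at 14.

## Further compounds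

F1 | step 7 | (P)-4,4,5,5-tetramethyl-2-[(4R)-4-[(triethylsilyl)oxy]hexa-1,2,5-trien-1-yl]-1,3,2-dioxaborolane | C=C[C@@H](O[Si](CC)(CC)CC)C([H])=[C@@]=C([H])B1OC(C)(C)C(C)(C)O1
F2 | step 9 | (4R,5S)-5-[(1S,2S,5S)-2-hydroxy-5-methyl-2-(prop-1-en-2-yl)cyclopent-3-en-1-yl]-4-[(1R)-1-hydroxyprop-2-en-1-yl]-3-methylideneoxolan-2-one | CC(=C)[C@]1(O)C=C[C@H](C)[C@H]1[C@H]2OC(=O)C(=C)[C@@H]2[C@H](O)C=C
F3 | step 9 | (1S,4S,5S,6S,7R,8R)-1,8-dihydroxyguaia-2,9,11(13)-trien-12,6-olide | CC1=C[C@@H](O)[C@H]2C(=C)C(=O)O[C@@H]2[C@@H]3[C@@H](C)C=C[C@@]13O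
F4 | step 9 | (1S,4S,5S,6S,7S,8R)-1,8-bis[(triethylsilyl)oxy]guaia-2,9,11(13)-trien-12,6-olide | CC1=C[C@@H](O[Si](CC)(CC)CC)[C@H]2C(=C)C(=O)O[C@@H]2[C@@H]3[C@@H](C)C=C[C@@]13O[Si](CC)(CC)CC
F5 | step 12 | (4S,6S,7R,8S,9S,10S)-8-[(E)-but-2-enoyloxy]-9,10-epoxy-5-iodo-1-oxogermacra-2(Z),11(13)-dien-12,6-olide (C5 epimers) | C=C1C(=O)O[C@@H]2C(I)[C@@H](C)/C=C\C(=O)[C@@]3(C)O[C@H]3[C@@H](OC(=O)/C=C/C)[C@@H]12
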